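A closed flask and a well-mixed tank take the same 0.20 M of substrate for 6.0 h, the tank on average, and the question is which one puts more of its product into target.

| setting | cedar | larch | maple | Saturday's | Wednesday's |
|---|---|---|---|---|---|
| substrate | 0.20 M | 0.10 M | 0.40 M | 0.20 M | 0.20 M |
| remark | run made earlier | run made earlier | run made earlier | a closed flask charged with all of it at once and left for 6.0 h | a single well-mixed tank run continuously and read at steady state, 6.0 h in it on average |
| time |  |  |  | 6.0 h |  |

| run | time / h | target / % | side product / % | substrate / % |
|---|---|---|---|---|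
| cedar | 0.250 | 0 | 6 | 95 |
| cedar | 0.417 | 0 | 0 | 95 |
| cedar | 0.667 | 1 | 1 | 93 |
| cedar | 1.00 | 2 | 0 | 93 |
| cedar | 1.50 | 0 | 0 | 91 |
| cedar | 2.50 | 3 | 4 | 86 |
| cedar | 4.00 | 2 | 5 | 78 |
| larch | 0.417 | 0 | 0 | 99 |
| larch | 1.00 | 0 | 0 | 92 |
| larch | 2.00 | 5 | 0 | 84 |
| larch | 3.00 | 4 | 0 | 81 |
| larch | 4.00 | 6 | 3 | 78 |
| larch | 6.00 | 6 | 7 | 72 |
| larch | 8.00 | 5 | 7 | 72 |
| maple | 0.417 | 1 | 1 | 99 |
| maple | 1.00 | 4 | 0 | 91 |
| maple | 2.00 | 2 | 1 | 88 |
| maple | 3.00 | 1 | 8 | 78 |
| maple | 4.00 | 4 | 6 | 80 |
| maple | 6.00 | 2 | 13 | 70 |
| maple | 8.00 | 0 | 20 | 62 |

(each reading ± 2 percentage points)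

- percentages count the substrate that a species holds: one side product counts as two
- the stated concentrations are those of everything mixed, before any reaction; amounts are the same in each set-up
- the numbers in the tables scatter by 2 percentage points (one standard deviation)
- the earlier runs were made in a closed, stirred flask

* the set-up with the highest share of target in all that became target or side product, at the outlet or at the end ("none" if the first two lie within 2 percentage points) (Saturday's / Wednesday's / none)
* share of target in all that became target or side product, at the outlet or at the end, Saturday's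
* share of target in all that became target or side product, at the outlet or at the end, Wednesday's

Target, T in percent, reads nearly constant. From 3.00 h on, the larch run holds it between 4% and 6%, while side product, B in percent, reads 8% at 3.00 h and 20% at 8.00 h in the maple run. Freeze T (a quasi-steady state), and this reckoning lets B grow with T and with time. The ratio B/T read at 6.00 h is higher at the higher charge c: 1.17 at 0.10 M, 6.50 at 0.40 M. Pooling both runs:

g = ΣB / Σ(T·c) = 14.3 L mol⁻¹

This g, a reading that carries the scatter, is the side product per target per unit of charge at that time in a closed flask. The share of target then follows: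

T/(T+B) = 1/(1+g·c) = 25.9% for Saturday's flask

The weak link is the freezing from time zero. Side product still reads 0% at 2.00 h in the larch run and 1% in the maple run, so this reckoning lets a closed flask make side product for about the last 4.00 h of its 6.0 h. Wednesday's tank, read at steady state, is reckoned at its T for its whole average time t, here 6.0 h:

g_tank = g·t/(t − 2.00 h) = 21.4 L mol⁻¹, share 18.9% for Wednesday's tank

The forecast, made apart, also puts Saturday's first, at 27% (19% to 36%) against 22% (14% to 31%), noting that “Target appears before side product and its share falls with concentration”. Both its figures stand higher than the reckoning here .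

Saturday's flask gives 29.3% and Wednesday's tank 20.7%, so Saturday's leads.

    substrate ⇌ intermediate (K = 0.340, k = 2.30 × 10⁻⁵ s⁻¹)
    intermediate ⇌ target (K = 0.310, k = 1.10 × 10⁻⁴ s⁻¹)
    substrate + target → side product (k = 5.90 × 10⁻⁴ L mol⁻¹ s⁻¹)

At 6.00 h, target in Saturday's flask is made 1.19 times as fast as it is used up. For the same flask with 0.80 M of substrate, g = 14.3 L mol⁻¹ reckons a share of 8.04%, and the flask gives 8.93%.

(The readings were generated by integration with made-up constants; scatter was added.)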